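One ratio is worth carrying for this flask: product over starting material, once the catalysed route stands level. Time drops out of that ratio.

solid substrate 0.050 M; precatalyst 5.0 µM; time 2.5 h

    starting material + enzyme ⇌ complex (K1 = 11 /M, k1 = 25000 /M/s)
    complex ⇌ enzyme + product (K2 = 0.017 M, k2 = 250 /s)
    solid substrate ⇌ starting material, rate k3*(cs3 - [starting material]) while solid is left; crystals form when [starting material] > cs3 (cs3 = 49 mM, k3 = 0.0074 /s)
    enzyme → spent catalyst (k4 = 3.3 × 10⁻⁶ /s)
    precatalyst ⇌ enzyme (K5 = 0.15, k5 = 0.0066 /s)

- solid substrate is a solid; its amount is given per volume of the solution
- at the start none of the solid substrate is in solution
- what has only dissolved of solid substrate counts as not reacted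
- the reaction counts as stopped when no species that holds the solid substrate changes by six tenths of a point or more over the second half of the time
- starting material means what is dissolved; the solid is not counted in it
- run time (flask): 2.5 h

- why nothing more happens at 2.5 h, or that something still does (for what has run out or reacted, a solid counts together with what of it has only dissolved) (it is still moving / no working catalyst is left / forward and back rates have come level / all of the solid substrate has reacted)
- product at 2.5 h, in percent of the solid substrate charged
- starting material at 2.5 h, in percent of the solid substrate charged

**Examiner:** Why does time drop out?

**Candidate:** At level rates, each step's forward rate equals its back rate. The first step then gives complex over starting material times enzyme as 11 /M. The second gives enzyme times product over complex as 0.017 M. Multiply them, and enzyme and complex cancel. Call K the level ratio, product concentration over starting material concentration when both catalysed steps stand level. Here K is 0.187.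

**Examiner:** What do you commit to?

**Candidate:** If the solid dissolves wholly, the charge splits by K. That gives product 15.8 % and starting material 84.2 %. The catalyst charge is 0.0100 % of the solid substrate charge, so I ignore what it binds.

**Examiner:** But starting material cannot stay dissolved above 49 mM. Does the solid dissolve wholly?

**Candidate:** Call C the charge at which starting material, at level ratio, just touches solubility. C is the solubility times one plus K, so 58.2 mM. This flask holds 0.050 M, which is less, so I expect no solid at the end. The margin is 8.20 mM.

**Examiner:** With a trace of catalyst, is there time?

**Candidate:** The time constant of dissolving is about 2.25 min, far shorter than the run. Leaving complex out of the balance, the precatalyst yields about 0.652 µM of enzyme. With complex held steady, I reckon the route relaxes in about 1.63 min, also far shorter than the run. The enzyme's half-life against spending is 58.3 h, far longer than the run. So I expect level rates, with enzyme still at work.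

The forecast says forward and back rates have come level, with product 15.8 % (range 15.5 % to 16 %) and starting material 84.2 % (range 84 % to 84.5 %). Its words are: “the mixture simply sits at equilibrium with active catalyst still present”.

The simulation gives forward and back rates have come level, with product 15.8 % and starting material 84.2 %.

In this flask, product stops at the share that K of 0.187 sets because of the backward run from enzyme + product to complex: with that run taken away, product reaches >99.9 % against 15.8 %. The neighbour flask with 0.20 M of solid substrate lies above C, so its starting material should hold at 49 mM, and K then puts product at 4.58 % of that charge. That neighbour reads 4.58 % product at 2.50 h, with 70.9 % of its charge still solid.

Its constants were drawn at random within sensible limits; no experiment stands behind them.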